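Ring A is numbered C1 (CH3), C2 (H), C3 (OH), C4 (CO2H), C5 (ether O), C6 (lactone C=O); ring B is C1′ (ester O), C2′ (CH2OH), C3′ (OH), C4′/C5′ (phthalide), C6′ (ether O). The route exploits the neighbouring C5 (oxygen) and C4 (carboxyl) of ring A beside the C3 oxygen, forming the C5–O–C6′ ether and C4–CO2H bonds together. In a depside joined C6–C(=O)–O–C1′, fluoride releases a C6′ phenoxide and a C4–C5 aryne; the phenoxide closes the seven-membered ring at C5 and the C4 anion captures CO2. The precursor is an ortho-silylaryl triflate (C4 SiMe3, C5 OTf) bearing a C6′ silyl ether and acetal protection.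

Key step: step 17

Assumption: orcinol, methyl atratate and (for one fallback) 3-fluoro-5-methylphenol are taken as commercially available.

Remarks on the design:
- The phthalide names of the ring-B compounds use the locants of 2-benzofuran-1(3H)-one: position 1 is the carbonyl, 3 the CH2, 4–7 the aromatic positions. Position 4 = C6′, 5 = C1′, 6 = C2′, 7 = C3′.
- The permanent protecting groups are acetals only: a MOM ether on the C3 oxygen and one isopropylidene acetal (acetonide) tying the C3′ oxygen to the C2′ CH2O. The precursor then has no O–H to protonate the aryl anion, and one aqueous acid step at the end suffices. No hydrogenolysis is run on a molecule that contains the free benzylic alcohol.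
- The C6′ oxygen carries a triisopropylsilyl group: it is still cleaved by fluoride, but it does not migrate to the neighbouring C1′ oxygen during the slow esterification.
- The aryne is generated with KF/18-crown-6 in THF, so that neither acetonitrile nor an ammonium ion with β-hydrogens is present as a proton source.
- The site of benzylation in 18 and of acylation in 23 should be confirmed by HMBC/NOE before material is carried on.

Step 1
Reactants: 1 orcinol
Product: 2 3-(methoxymethoxy)-5-methylphenol
Conditions: MOMCl (1.0 equiv), iPr2NEt, CH2Cl2, 0 °C → rt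
Reagents that add atoms: chloromethyl methyl ether, COCCl
Why: Williamson-type O-alkylation of one phenol of the symmetric diol with a chloromethyl ether is statistical, and the bis-ether and unchanged 1 are separated and recycled, which is acceptable for the first step on a bulk chemical.

Step 2
Reactants: 2 3-(methoxymethoxy)-5-methylphenol
Product: 3 3-(methoxymethoxy)-5-methylphenyl N-(propan-2-yl)carbamate
Conditions: iPrNCO, Et3N (cat.), CH2Cl2, rt
Reagents that add atoms: isopropyl isocyanate, CC(C)N=C=O
Why: Carbamoylation by base-catalysed addition of the phenol to the isocyanate installs a strong directing group that is later removed under mild basic conditions.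

Step 3
Reactants: 3 3-(methoxymethoxy)-5-methylphenyl N-(propan-2-yl)carbamate
Product: 7 3-(methoxymethoxy)-5-methyl-2-(trimethylsilyl)phenyl N-(propan-2-yl)carbamate, via N-silyl carbamate 4 (not isolated), via aryllithium 5 (not isolated), via C-silylated N-silyl carbamate 6 (not isolated)
Conditions: TBSOTf, TMEDA, Et2O, 0 °C → rt; n-BuLi, TMEDA, −78 °C; TMSCl, −78 °C → rt; aq. NaHSO4
Reagents that add atoms: chlorotrimethylsilane, C[Si](C)(C)Cl
Why: Directed ortho-metalation after in situ N-silylation puts lithium on the carbon between the carbamate and MOM oxygens (future C4 of ring A), where both groups direct, and TMSCl silylates it while the labile N–Si bond is hydrolysed on work-up.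

Step 4
Reactants: 7 3-(methoxymethoxy)-5-methyl-2-(trimethylsilyl)phenyl N-(propan-2-yl)carbamate
Product: 8 3-(methoxymethoxy)-5-methyl-2-(trimethylsilyl)phenol
Conditions: Et2NH, DBU, MeCN, 40 °C
Reagents that add atoms: none
Why: Base-induced cleavage of the N-monoalkyl aryl carbamate (E1cB elimination to the isocyanate, trapped by Et2NH as a urea) leaves the aryl C–Si bond and the MOM ether untouched.

Step 5
Reactants: 8 3-(methoxymethoxy)-5-methyl-2-(trimethylsilyl)phenol
Product: 9 2-hydroxy-4-(methoxymethoxy)-6-methyl-3-(trimethylsilyl)benzaldehyde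
Conditions: MgCl2, Et3N, (CH2O)n, MeCN, 80 °C
Reagents that add atoms: formaldehyde (as paraformaldehyde), C=O
Why: Casnati–Skattebøl ortho-formylation delivers formaldehyde from the magnesium phenoxide to the only free ortho carbon (future C6 of ring A) and a second equivalent oxidises the benzylic alkoxide to the aldehyde, without the acid that would protodesilylate the ring.

Step 6
Reactants: 9 2-hydroxy-4-(methoxymethoxy)-6-methyl-3-(trimethylsilyl)benzaldehyde
Product: 10 2-formyl-5-(methoxymethoxy)-3-methyl-6-(trimethylsilyl)phenyl trifluoromethanesulfonate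
Conditions: Tf2O, pyridine, CH2Cl2, −10 → 0 °C
Reagents that add atoms: trifluoromethanesulfonic anhydride, O=S(=O)(OS(=O)(=O)C(F)(F)F)C(F)(F)F
Why: O-Sulfonylation of the hindered, hydrogen-bonded phenol with the anhydride under pyridine buffering gives the ortho-silylaryl triflate.

Step 7
Reactants: 10 2-formyl-5-(methoxymethoxy)-3-methyl-6-(trimethylsilyl)phenyl trifluoromethanesulfonate
Product: 11 4-(methoxymethoxy)-6-methyl-2-(trifluoromethanesulfonyloxy)-3-(trimethylsilyl)benzoic acid
Conditions: NaClO2, NaH2PO4, 2-methyl-2-butene, t-BuOH/H2O, rt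
Reagents that add atoms: sodium chlorite, [Na+].[O-]Cl=O
Why: Pinnick oxidation converts the hindered, non-enolisable aldehyde into the acid at buffered pH with a hypochlorite scavenger, which triflate, aryl silane and MOM ether tolerate.

Step 8
Reactants: 12 methyl atratate (methyl 2,4-dihydroxy-3,6-dimethylbenzoate)
Product: 14 methyl 2,4,5-trihydroxy-3,6-dimethylbenzoate, via potassium aryl sulfate 13 (not isolated)
Conditions: K2S2O8, aq. NaOH, 0 °C → rt; then aq. HCl, 80 °C, Ar
Reagents that add atoms: potassium peroxodisulfate, [K+].[K+].[O-]S(=O)(=O)OOS(=O)(=O)[O-]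
Why: Elbs persulfate oxidation makes the phenoxide attack peroxodisulfate through the only unsubstituted ring carbon (para to the 2-hydroxyl of the benzoate, future C6′) to give an aryl sulfate that resists further oxidation and is then hydrolysed in acid, while the hindered methyl ester survives.

Step 9
Reactants: 14 methyl 2,4,5-trihydroxy-3,6-dimethylbenzoate
Product: 15 methyl 2,4,5-triacetoxy-3,6-dimethylbenzoate
Conditions: Ac2O, pyridine, DMAP (cat.), rt
Reagents that add atoms: acetic anhydride, CC(=O)OC(C)=O
Why: Exhaustive DMAP-catalysed O-acetylation masks the air-sensitive hydroxyquinol and deactivates the ring for the radical step.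

Step 10
Reactants: 15 methyl 2,4,5-triacetoxy-3,6-dimethylbenzoate
Product: 16 methyl 2,4,5-triacetoxy-3,6-bis(bromomethyl)benzoate
Conditions: NBS (2.2 equiv), AIBN (cat.), PhCF3, reflux
Reagents that add atoms: N-bromosuccinimide, O=C1CCC(=O)N1Br
Why: Wohl–Ziegler bromination can only abstract benzylic hydrogen, once at each methyl group, because the ring is fully substituted and electron-poor as the triacetate.

Step 11
Reactants: 16 methyl 2,4,5-triacetoxy-3,6-bis(bromomethyl)benzoate
Product: 17 4,5,7-trihydroxy-6-(hydroxymethyl)phthalide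
Conditions: 1 M aq. H2SO4/1,4-dioxane, 80 °C, Ar
Reagents that add atoms: water, O
Why: Acid-catalysed solvolysis of both benzylic bromides, lactonisation of the new hydroxymethyl group onto the neighbouring ester (phthalide formation) and hydrolysis of the three aryl acetates run under one set of conditions, and with every ring position substituted the benzylic cation can only return to the alcohol.

Step 12
Reactants: 17 4,5,7-trihydroxy-6-(hydroxymethyl)phthalide
Product: 18 5-(benzyloxy)-4,7-dihydroxy-6-(hydroxymethyl)phthalide
Conditions: BnBr (1.0 equiv), KHCO3, DMF, rt → 40 °C, Ar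
Reagents that add atoms: benzyl bromide, BrCc1ccccc1
Why: Williamson etherification under weak-base control should alkylate the 5-hydroxyl (the C1′ oxygen) preferentially, because this hydroxyl, para to the lactone carbonyl, is the most acidic, the 7-hydroxyl is hydrogen-bonded to the carbonyl and the primary alcohol is not deprotonated.

Step 13
Reactants: 18 5-(benzyloxy)-4,7-dihydroxy-6-(hydroxymethyl)phthalide
Product: 19 5-(benzyloxy)-4-hydroxyphthalide acetonide (CMe2 bridging the 7-oxygen and the 6-CH2O)
Conditions: Me2C(OMe)2, PPTS (cat.), acetone, rt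
Reagents that add atoms: 2,2-dimethoxypropane, COC(C)(C)OC
Why: Acid-catalysed transacetalisation gives the six-membered isopropylidene acetal of the salicyl alcohol unit, and with the 5-oxygen benzylated the 7-oxygen is the only phenol that can close it.

Step 14
Reactants: 19 5-(benzyloxy)-4-hydroxyphthalide acetonide
Product: 20 5-(benzyloxy)-4-(triisopropylsilyloxy)phthalide acetonide
Conditions: TIPSOTf, 2,6-lutidine, CH2Cl2, 0 °C
Reagents that add atoms: triisopropylsilyl trifluoromethanesulfonate, CC(C)[Si](OS(=O)(=O)C(F)(F)F)(C(C)C)C(C)C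
Why: O-Silylation of the only remaining phenol (on C6′) with a silyl triflate and a hindered pyridine base installs a bulky group that does not migrate between neighbouring oxygens.

Step 15
Reactants: 20 5-(benzyloxy)-4-(triisopropylsilyloxy)phthalide acetonide
Product: 21 5-hydroxy-4-(triisopropylsilyloxy)phthalide acetonide (ring-B phenol, C1′ hydroxyl free)
Conditions: H2 (1 atm), Pd/C, EtOAc, rt
Reagents that add atoms: none
Why: Hydrogenolysis of the aryl benzyl ether over Pd/C under neutral conditions is tolerated by the silyl ether, the acetonide and the lactone.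

Step 16
Reactants: 11 4-(methoxymethoxy)-6-methyl-2-(trifluoromethanesulfonyloxy)-3-(trimethylsilyl)benzoic acid; 21 5-hydroxy-4-(triisopropylsilyloxy)phthalide acetonide
Product: 23 depside precursor (aryl ester at the C1′ oxygen), via acid chloride 22 (not isolated)
Conditions: 11, Me2C=C(Cl)NMe2, CH2Cl2, 0 °C → rt; then 21, Et3N, DMAP, CH2Cl2, 0 → 40 °C
Reagents that add atoms: none
Why: Esterification through the acid chloride, made under neutral conditions with an α-chloroenamine so that no HCl reaches the acetals, followed by DMAP-catalysed acyl transfer to the phenol is the standard answer to a doubly ortho-substituted acid.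

Step 17
Reactants: 23 depside precursor; 24 carbon dioxide
Product: 29 protected depsidone acid (C3 MOM ether; C2′/C3′ acetonide; C4 CO2H free), via potassium phenoxide 25 (not isolated), via aryne phenoxide 26 (not isolated), via aryl anion 27 (not isolated), via potassium carboxylate 28 (not isolated)
Conditions: KF, 18-crown-6, CO2 (1 atm, solution pre-saturated), THF (0.01 M), −20 °C → rt; cold dilute aq. H2SO4 work-up
Reagents that add atoms: carbon dioxide, O=C=O
Why: Proposed new method: fluoride is expected to cleave the phenolic Si–O bond at C6′ first and then the hindered C4–Si bond with loss of the C5 triflate, so that the C6′ phenoxide is waiting when the C4–C5 aryne appears, adds to C5, and leaves a C4 aryl anion (flanked by the C3 and C5 oxygens) that is carboxylated by dissolved CO2 before it meets a proton, since solvent, counter-ion and substrate offer no O–H, N–H or ammonium C–H. The closest known reaction types are the three-component coupling of arynes with amine nucleophiles and CO2, the O-arylation of phenoxides by arynes, and the capture of the aryl anion formed in such an O-arylation by a neighbouring ester carbonyl (xanthone formation). The seven-membered ring closes in a 7-exo-dig mode, because the ester tether lets the C6′ oxygen reach C5 but not C4 (which would need an 8-endo closure), and the C3 alkoxy group polarises the aryne in the same sense (nucleophile meta, anion ortho to oxygen). No stereocentre is formed. The step needs attack at C5 by the C6′ oxygen before any 1,2-shift of the aroyl group from the C1′ to the C6′ oxygen, and the doubly ortho-substituted aroyl group (C1 methyl and C5 triflate, the latter buttressed by the C4 silyl group) together with the low temperature at which the phenoxide is released should keep that shift slower than aryne formation and ring closure.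

Step 18
Reactants: 29 protected depsidone acid
Product: 30 conneotricone
Conditions: 1 M aq. H2SO4/THF, 40 °C
Reagents that add atoms: none
Why: Acid-catalysed hydrolysis of the two acetals (aryl MOM ether and isopropylidene acetal) with a non-nucleophilic acid in aqueous medium, where the benzylic alcohol can only exchange with water, gives the target without a reductive step.

Compound list
1 | orcinol (5-methylbenzene-1,3-diol) | Cc1cc(O)cc(O)c1 | starting material
2 | 3-(methoxymethoxy)-5-methylphenol | COCOc1cc(C)cc(O)c1 | intermediate
3 | 3-(methoxymethoxy)-5-methylphenyl N-(propan-2-yl)carbamate | COCOc1cc(C)cc(OC(=O)NC(C)C)c1 | intermediate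
4 | 3-(methoxymethoxy)-5-methylphenyl N-(tert-butyldimethylsilyl)-N-(propan-2-yl)carbamate | COCOc1cc(C)cc(OC(=O)N(C(C)C)[Si](C)(C)C(C)(C)C)c1 | intermediate (not isolated)
5 | 2-lithio derivative of 4 (lithium on the carbon between the two oxygens) | [Li]c1c(OCOC)cc(C)cc1OC(=O)N(C(C)C)[Si](C)(C)C(C)(C)C | intermediate (not isolated)
6 | 3-(methoxymethoxy)-5-methyl-2-(trimethylsilyl)phenyl N-(tert-butyldimethylsilyl)-N-(propan-2-yl)carbamate | COCOc1cc(C)cc(OC(=O)N(C(C)C)[Si](C)(C)C(C)(C)C)c1[Si](C)(C)C | intermediate (not isolated)
7 | 3-(methoxymethoxy)-5-methyl-2-(trimethylsilyl)phenyl N-(propan-2-yl)carbamate | COCOc1cc(C)cc(OC(=O)NC(C)C)c1[Si](C)(C)C | intermediate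
8 | 3-(methoxymethoxy)-5-methyl-2-(trimethylsilyl)phenol | COCOc1cc(C)cc(O)c1[Si](C)(C)C | intermediate
9 | 2-hydroxy-4-(methoxymethoxy)-6-methyl-3-(trimethylsilyl)benzaldehyde | COCOc1cc(C)c(C=O)c(O)c1[Si](C)(C)C | intermediate
10 | 2-formyl-5-(methoxymethoxy)-3-methyl-6-(trimethylsilyl)phenyl trifluoromethanesulfonate | COCOc1cc(C)c(C=O)c(OS(=O)(=O)C(F)(F)F)c1[Si](C)(C)C | intermediate
11 | 4-(methoxymethoxy)-6-methyl-2-(trifluoromethanesulfonyloxy)-3-(trimethylsilyl)benzoic acid (ring-A acid) | COCOc1cc(C)c(C(=O)O)c(OS(=O)(=O)C(F)(F)F)c1[Si](C)(C)C | intermediate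
12 | methyl atratate (methyl 2,4-dihydroxy-3,6-dimethylbenzoate) | COC(=O)c1c(C)cc(O)c(C)c1O | starting material
13 | potassium 2,4-dihydroxy-5-(methoxycarbonyl)-3,6-dimethylphenyl sulfate | COC(=O)c1c(C)c(OS(=O)(=O)[O-])c(O)c(C)c1O.[K+] | intermediate (not isolated)
14 | methyl 2,4,5-trihydroxy-3,6-dimethylbenzoate | COC(=O)c1c(C)c(O)c(O)c(C)c1O | intermediate
15 | methyl 2,4,5-triacetoxy-3,6-dimethylbenzoate | COC(=O)c1c(C)c(OC(C)=O)c(OC(C)=O)c(C)c1OC(C)=O | intermediate
16 | methyl 2,4,5-triacetoxy-3,6-bis(bromomethyl)benzoate | COC(=O)c1c(CBr)c(OC(C)=O)c(OC(C)=O)c(CBr)c1OC(C)=O | intermediate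
17 | 4,5,7-trihydroxy-6-(hydroxymethyl)phthalide (2-benzofuran-1(3H)-one numbering) | O=C1OCc2c1c(O)c(CO)c(O)c2O | intermediate
18 | 5-(benzyloxy)-4,7-dihydroxy-6-(hydroxymethyl)phthalide | O=C1OCc2c1c(O)c(CO)c(OCc3ccccc3)c2O | intermediate
19 | 5-(benzyloxy)-4-hydroxyphthalide acetonide: 2,2-dimethyl-4H-1,3-dioxine ring fused at positions 6 and 7, ring oxygen on position 7, ring CH2 on position 6 | O=C1OCc2c(O)c(OCc3ccccc3)c4COC(C)(C)Oc4c12 | intermediate
20 | 5-(benzyloxy)-4-(triisopropylsilyloxy)phthalide acetonide (same acetonide as 19) | O=C1OCc2c(O[Si](C(C)C)(C(C)C)C(C)C)c(OCc3ccccc3)c4COC(C)(C)Oc4c12 | intermediate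
21 | 5-hydroxy-4-(triisopropylsilyloxy)phthalide acetonide (ring-B phenol; C1′ hydroxyl free, C6′ OSi(iPr)3) | O=C1OCc2c(O[Si](C(C)C)(C(C)C)C(C)C)c(O)c3COC(C)(C)Oc3c12 | intermediate
22 | 4-(methoxymethoxy)-6-methyl-2-(trifluoromethanesulfonyloxy)-3-(trimethylsilyl)benzoyl chloride | COCOc1cc(C)c(C(Cl)=O)c(OS(=O)(=O)C(F)(F)F)c1[Si](C)(C)C | intermediate (not isolated)
23 | depside precursor: aryl ester of acid 11 at the 5-oxygen (C1′) of 21; ring A carries C3 OMOM, C4 SiMe3, C5 OTf; ring B carries C6′ OSi(iPr)3 and the C2′/C3′ acetonide | COCOc1cc(C)c(C(=O)Oc2c3COC(C)(C)Oc3c3C(=O)OCc3c2O[Si](C(C)C)(C(C)C)C(C)C)c(OS(=O)(=O)C(F)(F)F)c1[Si](C)(C)C | intermediate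
24 | carbon dioxide | O=C=O | starting material
25 | potassium C6′ phenoxide of 23 (silyl triflate intact) | COCOc1cc(C)c(C(=O)Oc2c3COC(C)(C)Oc3c3C(=O)OCc3c2[O-])c(OS(=O)(=O)C(F)(F)F)c1[Si](C)(C)C.[K+] | intermediate (not isolated)
26 | C4–C5 aryne of ring A carrying the C6′ phenoxide | COCOC1=CC(C)=C(C(=O)Oc2c3COC(C)(C)Oc3c3C(=O)OCc3c2[O-])C#C1.[K+] | intermediate (not isolated)
27 | cyclised depsidone C4 aryl anion (potassium salt) | COCOc1cc(C)c2C(=O)Oc3c4COC(C)(C)Oc4c4C(=O)OCc4c3Oc2[c-]1.[K+] | intermediate (not isolated)
28 | potassium C4 carboxylate of the protected depsidone | COCOc1cc(C)c2C(=O)Oc3c4COC(C)(C)Oc4c4C(=O)OCc4c3Oc2c1C(=O)[O-].[K+] | intermediate (not isolated)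
29 | protected depsidone acid: C3 OMOM, C4 CO2H, C2′/C3′ acetonide | COCOc1cc(C)c2C(=O)Oc3c4COC(C)(C)Oc4c4C(=O)OCc4c3Oc2c1C(=O)O | intermediate
30 | conneotricone | Cc1cc(O)c(C(=O)O)c2c1C(=O)Oc1c(CO)c(O)c3c(c1O2)COC3=O | target

Total step count: 18 (ring A: steps 1–7; ring B: steps 8–15; union and end game: steps 16–18).
Longest linear sequence: 11 steps (steps 8–18, from methyl atratate).

Steps most likely to fail

Step 17 (Proposed new method). The C4 aryl anion may be protonated (by traces of water, by C–H bonds of the crown ether or by the phthalide CH2) faster than it is carboxylated. The aroyl group may shift from the C1′ to the C6′ oxygen while the phenoxide waits for the aryne. The aryne may also form before the phenoxide is released and be lost to fluoride addition. The fallback makes the two bonds separately by known reactions, with the carboxyl group in place first; it sets out from phenol 21 and commercial 3-fluoro-5-methylphenol (Cc1cc(O)cc(F)c1) and comes back to the route at target 30. MOM protection (MOMCl, iPr2NEt) gives 1-fluoro-3-(methoxymethoxy)-5-methylbenzene F1. Directed lithiation between fluorine and the acetal oxygen (n-BuLi, THF, −78 °C) and quenching with Boc2O gives tert-butyl 2-fluoro-6-(methoxymethoxy)-4-methylbenzoate F2. Bromination para to the acetal oxygen (NBS, DMF) gives tert-butyl 3-bromo-2-fluoro-6-(methoxymethoxy)-4-methylbenzoate F3. Bromine–magnesium exchange (iPrMgCl·LiCl, THF, −20 °C) and CO2 give 3-(tert-butoxycarbonyl)-2-fluoro-4-(methoxymethoxy)-6-methylbenzoic acid F4. Esterification with 21 under the conditions of step 16 gives the fluoro depside F5. CsF in DMF then frees the C6′ phenoxide, which displaces the C5 fluoride, activated by two ortho carbonyl groups, in an intramolecular SNAr reaction to give the protected depsidone tert-butyl ester F6. Aqueous trifluoroacetic acid removes the tert-butyl ester, the MOM group and the acetonide and gives 30.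

Step 16. Acyl transfer from a doubly ortho-substituted acid chloride to a phenol flanked by two ortho substituents may stall, and during a slow coupling the silyl group may still move to the C1′ oxygen, which would give the regioisomeric ester. The fallback makes the ester on the unsilylated catechol; it sets out from benzyl ether 19 and acid chloride 22 and comes back at precursor 23. Hydrogenolysis of 19 (H2, Pd/C, EtOAc) gives the 4,5-dihydroxyphthalide acetonide F7. Its more acidic C1′ hydroxyl (para to the lactone carbonyl) is acylated with 22 and one equivalent of Et3N at −40 → 0 °C to give the C6′-hydroxy depside F8. Silylation of the C6′ hydroxyl (TIPSOTf, 2,6-lutidine, CH2Cl2, 0 °C) gives 23.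

Step 8. Over-oxidation of the electron-rich resorcinol dianion and low conversion are the usual weaknesses of persulfate oxidations. The fallback brings the oxygen in through a formyl group; it sets out from 12 and comes back at triol 14. Rieche formylation (Cl2CHOMe, TiCl4, CH2Cl2, 0 °C) at the only free ring position gives methyl 5-formyl-2,4-dihydroxy-3,6-dimethylbenzoate F9, and Dakin oxidation (H2O2, aq. NaOH, then acid, under Ar) of this ortho/para-hydroxy aldehyde gives 14.

Further compounds
F1 | step 17 | 1-fluoro-3-(methoxymethoxy)-5-methylbenzene | COCOc1cc(C)cc(F)c1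
F2 | step 17 | tert-butyl 2-fluoro-6-(methoxymethoxy)-4-methylbenzoate | COCOc1cc(C)cc(F)c1C(=O)OC(C)(C)C
F3 | step 17 | tert-butyl 3-bromo-2-fluoro-6-(methoxymethoxy)-4-methylbenzoate | COCOc1cc(C)c(Br)c(F)c1C(=O)OC(C)(C)C
F4 | step 17 | 3-(tert-butoxycarbonyl)-2-fluoro-4-(methoxymethoxy)-6-methylbenzoic acid | COCOc1cc(C)c(C(=O)O)c(F)c1C(=O)OC(C)(C)C
F5 | step 17 | fluoro depside: aryl ester of F4 at the 5-oxygen (C1′) of 21 | COCOc1cc(C)c(C(=O)Oc2c3COC(C)(C)Oc3c3C(=O)OCc3c2O[Si](C(C)C)(C(C)C)C(C)C)c(F)c1C(=O)OC(C)(C)C
F6 | step 17 | tert-butyl ester of protected depsidone acid 29 | COCOc1cc(C)c2C(=O)Oc3c4COC(C)(C)Oc4c4C(=O)OCc4c3Oc2c1C(=O)OC(C)(C)C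
F7 | step 16 | 4,5-dihydroxyphthalide acetonide (catechol; acetonide as in 19) | O=C1OCc2c(O)c(O)c3COC(C)(C)Oc3c12
F8 | step 16 | C6′-hydroxy depside (23 without the silyl group on the C6′ oxygen) | COCOc1cc(C)c(C(=O)Oc2c3COC(C)(C)Oc3c3C(=O)OCc3c2O)c(OS(=O)(=O)C(F)(F)F)c1[Si](C)(C)C
F9 | step 8 | methyl 5-formyl-2,4-dihydroxy-3,6-dimethylbenzoate | COC(=O)c1c(C)c(C=O)c(O)c(C)c1O
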